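**The question.** When alpha and beta stop at 25 min, which holds more of the charge, substrate or product, and how much?

| setting | north-east | south-west | alpha | beta |
|---|---|---|---|---|
| substrate | 0.050 M | 0.050 M | 0.050 M | 0.050 M |
| enzyme | 2.5 µM | 2.8 µM | 2.2 µM | 3.3 µM |
| remark | run made earlier | run made earlier |  |  |
| time |  |  | 25 min | 25 min |

- north-east (time / min: substrate / %, product / %): 2.50: 90.6, 9.0; 5.00: 85.0, 15.1; 8.00: 78.9, 21.3; 10.0: 75.7, 23.9; 12.0: 72.4, 27.4
- south-west (time / min: substrate / %, product / %): 2.50: 90.2, 9.9; 5.00: 84.0, 16.7; 8.00: 77.5, 21.8; 10.0: 74.7, 25.6; 12.0: 71.0, 28.6

(scatter of a reading: 0.3 percentage points)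

- which of these there is most of at the end, counted by the substrate in it, alpha (product / substrate)
- which of these there is most of at the end, counted by the substrate in it, beta (product / substrate)
- final amount of the leader among these, as a percentage of the substrate charged, in alpha
- final amount of the leader among these, as a percentage of the substrate charged, in beta



**Start rate.** I reckon with the rate, not the levels. I take it as proportional to enzyme and to substrate left, and I divide it by a brake: one plus a brake number times the share turned (product inhibition). The first and last readings of the north-east run give a brake number of 6.20. They also put the start rate of beta at 0.0676 min⁻¹ of its charge.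

**The slowing.** At half turned, lost substrate divides the rate by 2 and the brake divides it by 4.10, so the brake is the stronger. At its start rate, beta turns half its charge in 7.40 min. Summed along the way, the slowing stretches this to 28.0 min, the crossover time: the moment substrate and product stand equal. I assume it scales inversely with charged enzyme, a step the two runs try between 2.5 µM and 2.8 µM, and so estimate 42.0 min for alpha. Both estimates lie beyond the stop, so I expect substrate to lead in both flasks.

**The forecast.** It gives substrate at 61% in alpha and substrate at 53% in beta, adding that “beta is close to the crossover”. My law reaches those levels at 25.3 min in alpha and 24.5 min in beta, so we agree.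

**The result.** Substrate leads with 60.6% in alpha and 54.7% in beta.

    substrate + enzyme → product + enzyme, rate k1*[substrate]*[enzyme]/(1 + ([substrate]/Km1) + ([product]/Kp1)) (36.0 mM, 3.40 mM, k = 85000 L mol⁻¹ min⁻¹)
    2 enzyme ⇌ resting dimer, settled at all times (K = 3.20 × 10⁵ L mol⁻¹)

**What ran.** In beta, substrate turned to product throughout, with 23% of the turnover done after 2.50 min and half by 7.39 min. At 12.5 min and 25.0 min alike, beta's enzyme stood at 49.1% free beside 50.9% as resting dimer. Alpha's enzyme stood at 55.9% free, so at 25.0 min beta held 1.32 times alpha's free enzyme, less than the 1.50 of the charges on which my estimate for alpha rests.

**Second flask.** A neighbour of beta is charged with 0.020 M of substrate. Taking the brake as a matter of product concentration, its number falls to 2.48. The crossover time then drops from 28.0 min to 17.4 min, earlier than the stop, so product should lead. The computed flask holds 62.7% product and 37.3% substrate.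

The runs were generated by integration with made-up constants; noise was put on by code.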